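Readings and results come from a simulation with made-up constants.

In a one-step world, each part of the substrate lost would have stood as target, so I tested that on the earlier runs.

| flask | substrate | gas phase | remark | time |
|---|---|---|---|---|
| larch | 0.015 M | 6.8 mM (held) | run made earlier |  |
| ash | 0.073 M | 6.8 mM (held) | run made earlier |  |
| red | 0.025 M | 6.8 mM (held) |  | 0.50 min |
| green | 0.10 M | 6.8 mM (held) |  | 2.0 min |

| run | time / s | target / % | substrate / % |
|---|---|---|---|
| larch | 10.0 | 2 | 92 |
| larch | 15.0 | 6 | 92 |
| larch | 30.0 | 12 | 83 |
| larch | 50.0 | 19 | 65 |
| larch | 60.0 | 20 | 61 |
| larch | 80.0 | 29 | 57 |
| ash | 15.0 | 6 | 94 |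
| ash | 30.0 | 7 | 83 |
| ash | 40.0 | 9 | 73 |
| ash | 60.0 | 19 | 69 |
| ash | 80.0 | 27 | 61 |

(scatter of a reading: 2 percentage points)

- at the start none of the gas is dissolved
- steps thought possible: gas phase <-> dissolved gas; substrate + dissolved gas <-> target; substrate -> side product

- which one finishes higher in amount of target, in percent of the substrate charged ("neither" within 2 percentage points) (red / green / neither)
- amount of target at the end, in percent of the substrate charged, red
- amount of target at the end, in percent of the substrate charged, green

The larch run had lost 43.0 % of its charge at 80.0 s but held 29 % as target. I carried the ratio 0.674, the target share, meaning target held per part of substrate lost. It is the selectivity of the run, read from readings with scatter. The ash run gave 0.692 at 80.0 s. That was one pair of readings, each with a scatter of 2 percentage points, so it showed nothing firm about the charge.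

I then went two ways. The first replaced the larch curve by its mean slope, 0.00362 s⁻¹ of the charge. That gave 10.9 % for red and 43.5 % for green. The second took a first-order loss of substrate from the same reading, 0.00703 s⁻¹, and multiplied the loss by the share. That gave 12.8 % for red and 38.4 % for green.

For red the two ways lay 1.9 points apart, but both came from the same larch readings at 80.0 s, so that was no check. For green they parted, and the slope cheated. It kept the mean substrate of the larch run, 0.765 of the charge, but over 2.0 min the mean falls to 0.676. I committed to the second way.

The forecast said green, with 10 % for red and 33 % for green. That was below my green figure and below my red figure. It lowered its green figure with the words “The higher concentration may starve the dissolved gas a little”.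

The flasks gave green as the higher, with 27.2 % against 11.9 % for red.

    gas phase ⇌ dissolved gas, rate k1*(csat - [dissolved gas]) (kL = 0.0919 s⁻¹)
    substrate + dissolved gas ⇌ target (K = 170 M⁻¹, k = 1.28 M⁻¹ s⁻¹)
    substrate → side product (k = 0.00257 s⁻¹)

Green had lost 49.5 % of its charge, so its target share was 0.549, lower than the 0.674 I carried. Red's share was 0.630. A further flask, red with 0.10 M of substrate, read at 0.500 min, had lost 15.4 % of its charge and held 8.27 % as target, a share of 0.537.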